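Ring B is cut into a vinylketene (C6', C1', C2' plus the carbonyl carbon C3') and a silyl ynol ether (C4', C5'). The cut exploits the substitution of ring B: oxygens on C3' and C5' meta to each other, hydrogen on C4', and three neighbouring carbon substituents (prenyl on C6', the benzofuran-2-yl unit on C1', prenyl on C2'). Heating a racemic 2,4-diprenyl-3-(6-silyloxybenzofuran-2-yl)cyclobutenone with a C-silylated siloxyalkyne makes C3'-C4', C5'-C6' and C2'-C3' in one pericyclic cascade, closes ring B and places all five substituents. The cyclobutenone arises from a ketene/ynol ether [2+2], aryllithium addition and acid transposition; fluoride then strips the three silyl groups.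

Key step: step 9

Remark: prenyl = 3-methylbut-2-en-1-yl; primed locants belong to ring B, unprimed ones to the benzofuran. The C4 centre of the cyclobutenone is carried as the racemate because it becomes the aromatic carbon C2'; the target has no stereocentre. Compounds 1, 2, 7, 8, 13 and 18 are assumed to be purchased.

Step 1
Reactants: 1 2-methylbut-3-en-2-ol; 2 triethyl orthoacetate
Product: 4 ethyl 5-methylhex-4-enoate, via ketene acetal 3 (not isolated)
Conditions: MeC(OEt)3 (3 equiv), EtCO2H (cat.), 140 °C, EtOH distilled off
Reagents that add atoms: none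
Why: Johnson–Claisen rearrangement: acid-catalysed alcohol exchange and loss of ethanol give ketene acetal 3, whose chair-like [3,3] shift across the tertiary allylic C–O bond should deliver the trisubstituted alkene and the two-carbon ester arm together.

Step 2
Reactants: 4 ethyl 5-methylhex-4-enoate
Product: 5 5-methylhex-4-enoic acid
Conditions: LiOH·H2O, THF/MeOH/H2O, rt; then cold 1 M HCl to pH 3
Reagents that add atoms: lithium hydroxide, [Li+].[OH-]
Why: Ester saponification with hydroxide (acyl substitution), followed by brief cold acidification so that the trisubstituted alkene has no chance to lactonise onto the acid.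

Step 3
Reactants: 5 5-methylhex-4-enoic acid
Product: 6 5-methylhex-4-enoyl chloride
Conditions: (COCl)2, DMF (cat.), CH2Cl2, 0 °C to rt; volatiles removed, used crude
Reagents that add atoms: oxalyl chloride, O=C(Cl)C(=O)Cl
Why: Acid chloride formation with oxalyl chloride under DMF catalysis is a standard acyl substitution whose by-products are gases, and the isolated alkene should survive at or below room temperature.

Step 4
Reactants: 7 ethoxyacetylene; 8 prenyl bromide
Product: 10 1-ethoxy-5-methylhex-4-en-1-yne, via lithium ethoxyacetylide 9 (not isolated)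
Conditions: n-BuLi, THF, −78 °C; then 8, DMPU, −78 °C to rt
Reagents that add atoms: none
Why: SN2 alkylation of a lithium alkoxyacetylide at the primary allylic carbon of prenyl bromide, accelerated by the dipolar cosolvent; the acetylide is too weak a base to isomerise the skipped enyne.

Step 5
Reactants: 6 5-methylhex-4-enoyl chloride; 10 1-ethoxy-5-methylhex-4-en-1-yne
Product: 12 3-ethoxy-2,4-bis(3-methylbut-2-enyl)cyclobut-2-en-1-one (racemic), via prenylketene 11 (not isolated)
Conditions: Et3N, CH2Cl2, rt, 6 added slowly by syringe pump
Reagents that add atoms: none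
Why: Dehydrochlorination of 6 gives aldoketene 11, which should add to the ynol ether in a thermal ketene-alkyne [2+2] cycloaddition with the nucleophilic alkyne carbon (β to oxygen) bonding to the ketene carbonyl carbon, so the ethoxy group ends up on C3 as a vinylogous ester; the C4 stereocentre forms without control and is carried as the racemate.

Step 6
Reactants: 13 benzofuran-6-ol
Product: 14 6-(triisopropylsilyloxy)benzofuran
Conditions: i-Pr3SiCl, imidazole, DMF, rt
Reagents that add atoms: triisopropylsilyl chloride, CC(C)[Si](Cl)(C(C)C)C(C)C
Why: Imidazole-promoted silylation of a phenol; the triisopropylsilyl ether should withstand n-BuLi at −78 °C, dilute acid and heating, and falls to fluoride at the end.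

Step 7
Reactants: 14 6-(triisopropylsilyloxy)benzofuran; 12 3-ethoxy-2,4-bis(3-methylbut-2-enyl)cyclobut-2-en-1-one
Product: 17 2,4-bis(3-methylbut-2-enyl)-3-[6-(triisopropylsilyloxy)benzofuran-2-yl]cyclobut-2-en-1-one (racemic), via 2-lithiobenzofuran 15 (not isolated), via carbinol adduct 16 (not isolated)
Conditions: n-BuLi, THF, −78 °C; then 12, −78 °C; then 1 M HCl, THF, 0 °C
Reagents that add atoms: water, O
Why: Stork–Danheiser sequence: the benzofuran is lithiated at C2 (its most acidic C–H), 15 adds 1,2 to the vinylogous ester carbonyl of 12, and dilute acid ionises the doubly activated tertiary carbinol 16 to an ethoxy-stabilised cation whose hydrolysis transposes the carbonyl; the carbinol centre is destroyed and C4 stays racemic.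

Step 8
Reactants: 18 trimethylsilylacetylene
Product: 21 1-(triisopropylsilyloxy)-2-(trimethylsilyl)acetylene, via lithium silylacetylide 19 (not isolated), via lithium silylynolate 20 (not isolated)
Conditions: n-BuLi, THF, −78 °C; t-BuOOLi (from t-BuOOH + LiN(SiMe3)2), −78 to 0 °C; i-Pr3SiOTf, −78 °C; filtered through basic alumina, used at once
Reagents that add atoms: tert-butyl hydroperoxide, CC(C)(C)OO; triisopropylsilyl trifluoromethanesulfonate, CC(C)[Si](OS(=O)(=O)C(F)(F)F)(C(C)C)C(C)C
Why: Electrophilic oxygen transfer from lithium tert-butyl peroxide to the lithium acetylide gives ynolate 20 (acetylide oxidation), and the hard, bulky silyl triflate should capture this ambident anion on oxygen, as in the established preparation of triisopropylsilyl ynol ethers from terminal alkynes.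

Step 9
Reactants: 17 2,4-bis(3-methylbut-2-enyl)-3-[6-(triisopropylsilyloxy)benzofuran-2-yl]cyclobut-2-en-1-one; 21 1-(triisopropylsilyloxy)-2-(trimethylsilyl)acetylene
Product: 26 4'-(trimethylsilyl)-5',6-bis-O-(triisopropylsilyl)mulberrofuran V, via vinylketene 22 (not isolated), via vinylcyclobutenone 23 (not isolated), via dienylketene 24 (not isolated), via cyclohexadienone 25 (not isolated)
Conditions: 21 (2.5 equiv), degassed toluene, 80 °C then 100 °C, sealed tube, argon
Reagents that add atoms: none
Why: Thermal four-electron conrotatory opening of 17, with the C4 prenyl turning outward, gives vinylketene 22; its ketene carbon (C3') is attacked by the silyl-bearing alkyne carbon of 21 (C4') while the oxygen-bearing carbon (C5') bonds to C6' in a regiospecific [2+2] to give 23, which opens again to dienylketene 24, closes and tautomerises via 25 to phenol 26. The closest known reaction is the Danheiser benzannulation of cyclobutenones with siloxyalkynes, which gives resorcinol monosilyl ethers. Ring B closes by thermal disrotatory six-electron electrocyclisation of 24, which forms C2'-C3' between the ketene carbon and the prenyl-bearing diene terminus. No stereocentre is created, and the racemic C4 centre of 17 becomes the aromatic carbon C2'. The selectivity needed is the orientation of the ketene-alkyne union; it is secured by the polarisation of the ynol ether (the carbon β to oxygen is the nucleophile, and the cation developing on the oxygen-bearing carbon is also β to silicon), so the two oxygens must end up meta with C4' between them. Outward rotation leaves the C4 prenyl trans to the ketene and the other prenyl sits one carbon from the ketene terminus, so neither alkene can reach it for an internal [2+2], and the new hydroxyl, flanked by SiMe3 and prenyl, is shielded from acylation by 22.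

Step 10
Reactants: 26 4'-(trimethylsilyl)-5',6-bis-O-(triisopropylsilyl)mulberrofuran V
Product: 28 mulberrofuran V, via 4'-silyl triol 27 (not isolated)
Conditions: n-Bu4NF·3H2O (5 equiv), degassed THF, 0 °C to 40 °C, argon; then pH 6 phosphate buffer
Reagents that add atoms: none
Why: Fluoride-induced cleavage of the two aryl silyl ethers gives 27 as its phenoxide, which water protonates at C4' (the carbon between the two oxygens) to an α-silyl dienone that loses silicon to fluoride, a base-mediated ipso protodesilylation that avoids the acid under which ortho-prenyl phenols cyclise to chromans.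

Compound list
1 | 2-methylbut-3-en-2-ol | CC(C)(O)C=C | starting material
2 | triethyl orthoacetate | CCOC(C)(OCC)OCC | starting material
3 | 1-ethoxy-1-[(2-methylbut-3-en-2-yl)oxy]ethene (mixed ketene acetal) | C=C(OCC)OC(C)(C)C=C | intermediate
4 | ethyl 5-methylhex-4-enoate | CCOC(=O)CCC=C(C)C | intermediate
5 | 5-methylhex-4-enoic acid | OC(=O)CCC=C(C)C | intermediate
6 | 5-methylhex-4-enoyl chloride | ClC(=O)CCC=C(C)C | intermediate
7 | ethoxyacetylene | C#COCC | starting material
8 | prenyl bromide (1-bromo-3-methylbut-2-ene) | CC(C)=CCBr | starting material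
9 | lithium ethoxyacetylide | [Li]C#COCC | intermediate
10 | 1-ethoxy-5-methylhex-4-en-1-yne | CCOC#CCC=C(C)C | intermediate
11 | prenylketene (5-methylhexa-1,4-dien-1-one) | O=C=CCC=C(C)C | intermediate
12 | 3-ethoxy-2,4-bis(3-methylbut-2-enyl)cyclobut-2-en-1-one, racemic | CCOC1=C(CC=C(C)C)C(=O)C1CC=C(C)C | intermediate
13 | benzofuran-6-ol | Oc1ccc2ccoc2c1 | starting material
14 | 6-(triisopropylsilyloxy)benzofuran | CC(C)[Si](Oc1ccc2ccoc2c1)(C(C)C)C(C)C | intermediate
15 | 2-lithio-6-(triisopropylsilyloxy)benzofuran | [Li]c1cc2ccc(O[Si](C(C)C)(C(C)C)C(C)C)cc2o1 | intermediate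
16 | 3-ethoxy-2,4-bis(3-methylbut-2-enyl)-1-[6-(triisopropylsilyloxy)benzofuran-2-yl]cyclobut-2-en-1-ol, mixture of racemic diastereomers | CCOC1=C(CC=C(C)C)C(O)(c2cc3ccc(O[Si](C(C)C)(C(C)C)C(C)C)cc3o2)C1CC=C(C)C | intermediate
17 | 2,4-bis(3-methylbut-2-enyl)-3-[6-(triisopropylsilyloxy)benzofuran-2-yl]cyclobut-2-en-1-one, racemic | O=C1C(CC=C(C)C)=C(c2cc3ccc(O[Si](C(C)C)(C(C)C)C(C)C)cc3o2)C1CC=C(C)C | intermediate
18 | trimethylsilylacetylene | C#C[Si](C)(C)C | starting material
19 | lithium (trimethylsilyl)acetylide | [Li]C#C[Si](C)(C)C | intermediate
20 | lithium 2-(trimethylsilyl)ethynolate | [Li]OC#C[Si](C)(C)C | intermediate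
21 | 1-(triisopropylsilyloxy)-2-(trimethylsilyl)acetylene | C[Si](C)(C)C#CO[Si](C(C)C)(C(C)C)C(C)C | intermediate
22 | vinylketene from ring opening of 17, prenyl-bearing CH2 trans to the ketene carbon | O=C=C(CC=C(C)C)/C(c1cc2ccc(O[Si](C(C)C)(C(C)C)C(C)C)cc2o1)=C/CC=C(C)C | intermediate
23 | 4-vinylcyclobutenone: 4-prenyl-2-(trimethylsilyl)-3-(triisopropylsilyloxy)-4-[1-(6-triisopropylsilyloxybenzofuran-2-yl)-5-methylhexa-1,4-dienyl]cyclobut-2-en-1-one, racemic | O=C1C([Si](C)(C)C)=C(O[Si](C(C)C)(C(C)C)C(C)C)C1(CC=C(C)C)/C(c2cc3ccc(O[Si](C(C)C)(C(C)C)C(C)C)cc3o2)=C/CC=C(C)C | intermediate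
24 | dienylketene from ring opening of 23, ketene-bearing and aryl-bearing carbons cis on the central alkene | O=C=C([Si](C)(C)C)/C(O[Si](C(C)C)(C(C)C)C(C)C)=C(CC=C(C)C)\C(c1cc2ccc(O[Si](C(C)C)(C(C)C)C(C)C)cc2o1)=C\CC=C(C)C | intermediate
25 | 4,6-diprenyl-2-(trimethylsilyl)-3-(triisopropylsilyloxy)-5-(6-triisopropylsilyloxybenzofuran-2-yl)cyclohexa-2,4-dien-1-one, racemic | O=C1C([Si](C)(C)C)=C(O[Si](C(C)C)(C(C)C)C(C)C)C(CC=C(C)C)=C(c2cc3ccc(O[Si](C(C)C)(C(C)C)C(C)C)cc3o2)C1CC=C(C)C | intermediate
26 | 4'-(trimethylsilyl)-5',6-bis-O-(triisopropylsilyl)mulberrofuran V | CC(C)=CCc1c(O)c([Si](C)(C)C)c(O[Si](C(C)C)(C(C)C)C(C)C)c(CC=C(C)C)c1-c1cc2ccc(O[Si](C(C)C)(C(C)C)C(C)C)cc2o1 | intermediate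
27 | 4'-(trimethylsilyl)mulberrofuran V | CC(C)=CCc1c(O)c([Si](C)(C)C)c(O)c(CC=C(C)C)c1-c1cc2ccc(O)cc2o1 | intermediate
28 | mulberrofuran V | CC(C)=CCc1c(O)cc(O)c(CC=C(C)C)c1-c1cc2ccc(O)cc2o1 | target

Total step count: 10. Longest linear sequence: 7 steps (steps 1, 2, 3, 5, 7, 9, 10).

Steps most likely to fail

Step 9. At the temperature that ring opening of 17 demands, the siloxyalkyne may drift to a bis-silylketene by 1,3-silyl shift, or may trap the vinylketene too slowly, so that 22 is lost to dimerisation. The fallback sets out from 17 and 21 and rejoins the route at 26. It separates ketene generation from heating: 17 is opened photochemically (365 nm LED, flow reactor, toluene, 20 °C) in the presence of 21, so that the [2+2] to vinylcyclobutenone 23 occurs at room temperature and the ynol ether never sees heat. Compound 23 is then isolated and thermolysed alone (toluene, 80 to 100 °C), which should give 26 through 24 and 25. This staged route makes no compound outside the list (F0).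

Step 8. Oxygen transfer to the silylacetylide may stall, or peroxide and alkoxide may attack silicon and strip the C-silyl group. The fallback sets out from 7 and rejoins the route at 20. Compound 7 is deprotonated with n-BuLi and silylated with Me3SiCl to give 1-ethoxy-2-(trimethylsilyl)acetylene F1. Heating F1 neat at 120 °C (retro-ene loss of ethylene) should give (trimethylsilyl)ketene F2. Deprotonation of F2 with n-BuLi in THF at −100 °C gives ynolate 20 without any oxidant, and 20 is silylated with i-Pr3SiOTf as in step 8 to give 21.

Step 10. Cleavage of the aryl C–Si bond under fluoride may remain incomplete, and prolonged basic treatment exposes the electron-rich phenoxides to air oxidation. The fallback sets out from 26 and comes back at 28. The carbon-bound silicon is removed first by electrophilic ipso protodesilylation (CF3CO2H, 3 equiv, CH2Cl2, −20 °C). The carbon flanked by two oxygens should be protonated much faster than the prenyl alkenes, giving 5',6-bis-O-(triisopropylsilyl)mulberrofuran V F3. A short treatment with n-Bu4NF in THF at 0 °C then removes only the two oxygen-bound silyl groups and gives 28.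

Further compounds
F0 | step 9 | none | none
F1 | step 8 | 1-ethoxy-2-(trimethylsilyl)acetylene | CCOC#C[Si](C)(C)C
F2 | step 8 | (trimethylsilyl)ketene | C[Si](C)(C)C=C=O
F3 | step 10 | 5',6-bis-O-(triisopropylsilyl)mulberrofuran V | CC(C)=CCc1c(O)cc(O[Si](C(C)C)(C(C)C)C(C)C)c(CC=C(C)C)c1-c1cc2ccc(O[Si](C(C)C)(C(C)C)C(C)C)cc2o1
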